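**Retrosynthetic overview** (germacrane numbering: ring C1–C10; C6 = lactone O–CH, C7/C11 = butenolide β/α carbons, C12 = lactone C=O, C13 = CH2OAc, C8 = CHOAc)
1. Target 22 ⇐ diacetate 21 by twofold peracid epoxidation of the E,E-1(10),4-diene on its outer faces; the two oxiranes are the last rings formed.
2. Butenolide 19 ⇐ macrocyclic α-allenyl acetate 16 + CO2: one Pd-catalysed operation makes C11–C12 and O–C6 and moves the acetate from C6 to C13.
3. Enabling feature: in the furan-2(5H)-one ring the lactone O on C6 and the acetate O on C13 are 1,4-related across C7=C11, with the carboxyl carbon C12 on C11; this array is an isomer of [C6(OAc)–C7(=C11=C13H2) allene + CO2].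
4. Ten-membered carbocycle 15 ⇐ chloro-enal 13 by intramolecular Nozaki–Hiyama propargylation (C6–C7, delivers the exocyclic allene); 13 ⇐ geraniol (C10) + 4-chlorobut-2-yn-1-ol (C4), joined at C8–C9 by α-selective allylbarium addition, C8 set by Noyori transfer hydrogenation.
5. Ring order: carbocycle (step 11) → butenolide (step 13) → two oxiranes (step 16).

Key step: step 13

Remark (assumption): 15 and 16 are carried as mixtures of C6 epimers, because C6 becomes planar in step 13 and is set anew there.
Remark: aldehyde 6 is a reactive ynal and is meant to be used at once as a solution.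

**Step 1**
Reactants: 1 geraniol, (2E)-3,7-dimethylocta-2,6-dien-1-ol
Product: 2 geranyl 4-methoxybenzyl ether
Conditions: NaH, PMBCl, Bu4NI (cat.), THF/DMF, 0 °C → rt
Reagents that add atoms: 4-methoxybenzyl chloride, COc1ccc(CCl)cc1
Why: Williamson etherification of the primary allylic alkoxide protects the C6 oxygen with a group that can later be removed oxidatively; no stereocentre is involved.

**Step 2**
Reactants: 2 geranyl 4-methoxybenzyl ether
Product: 3 (2E,6E)-8-[(4-methoxybenzyl)oxy]-2,6-dimethylocta-2,6-dien-1-ol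
Conditions: SeO2 (cat.), t-BuOOH, salicylic acid (cat.), CH2Cl2, rt
Reagents that add atoms: tert-butyl hydroperoxide, CC(C)(C)OO (oxygen delivered through catalytic selenium dioxide, O=[Se]=O)
Why: Riley allylic oxidation (ene reaction then [2,3]-shift) should hydroxylate the (E)-methyl group of the terminal trisubstituted alkene selectively, which fixes the E geometry of the future C1=C10 bond.

**Step 3**
Reactants: 3 (2E,6E)-8-[(4-methoxybenzyl)oxy]-2,6-dimethylocta-2,6-dien-1-ol
Product: 4 1-({[(2E,6E)-8-chloro-3,7-dimethylocta-2,6-dien-1-yl]oxy}methyl)-4-methoxybenzene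
Conditions: MsCl, LiCl, 2,4,6-collidine, DMF, 0 °C
Reagents that add atoms: lithium chloride, [Li+].[Cl-]
Why: Mesylation with in situ SN2 displacement by chloride converts the primary allylic alcohol into the chloride without allylic transposition or loss of alkene geometry.

**Step 4**
Reactants: 5 4-chlorobut-2-yn-1-ol
Product: 6 4-chlorobut-2-ynal
Conditions: activated MnO2, CH2Cl2, rt; filtered solution used directly
Reagents that add atoms: none
Why: Manganese dioxide oxidation of a propargylic alcohol should stop cleanly at the ynal under neutral conditions that spare the propargylic chloride.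

**Step 5**
Reactants: 4 1-({[(2E,6E)-8-chloro-3,7-dimethylocta-2,6-dien-1-yl]oxy}methyl)-4-methoxybenzene; 6 4-chlorobut-2-ynal
Product: 8 rac-(6E,10E)-1-chloro-12-[(4-methoxybenzyl)oxy]-6,10-dimethyldodeca-6,10-dien-2-yn-4-ol, via allylbarium chloride 7 (not isolated)
Conditions: BaI2, lithium biphenylide (2 equiv), THF, rt (active Ba); 4, −78 °C; then 6, −78 °C; aq NH4Cl
Reagents that add atoms: none
Why: Carbonyl allylation with an allylbarium reagent is α-selective and retains alkene geometry, so the C8–C9 bond should form at the CH2 terminus to give the linear homoallylic propargylic alcohol (racemic at C8), with 1,2-addition to the ynal outrunning attack on its chloride at −78 °C.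

**Step 6**
Reactants: 8 rac-(6E,10E)-1-chloro-12-[(4-methoxybenzyl)oxy]-6,10-dimethyldodeca-6,10-dien-2-yn-4-ol
Product: 9 (6E,10E)-1-chloro-12-[(4-methoxybenzyl)oxy]-6,10-dimethyldodeca-6,10-dien-2-yn-4-one
Conditions: Dess–Martin periodinane, NaHCO3, CH2Cl2, 0 °C
Reagents that add atoms: none
Why: Buffered Dess–Martin oxidation gives the alkynyl ketone under neutral conditions, which should keep the β,γ-alkene out of conjugation.

**Step 7**
Reactants: 9 (6E,10E)-1-chloro-12-[(4-methoxybenzyl)oxy]-6,10-dimethyldodeca-6,10-dien-2-yn-4-one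
Product: 10 (4S,6E,10E)-1-chloro-12-[(4-methoxybenzyl)oxy]-6,10-dimethyldodeca-6,10-dien-2-yn-4-ol
Conditions: Ru[(S,S)-TsDPEN](p-cymene) (1 mol %, base-free amido complex), i-PrOH, rt
Reagents that add atoms: none
Why: Noyori asymmetric transfer hydrogenation of an alkynyl ketone, with the alkyne as the π-recognition element, should give the (S)-carbinol (C8 of the target) from the (S,S)-catalyst, and the neutral medium avoids alkene migration.

**Step 8**
Reactants: 10 (4S,6E,10E)-1-chloro-12-[(4-methoxybenzyl)oxy]-6,10-dimethyldodeca-6,10-dien-2-yn-4-ol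
Product: 11 tert-butyl{[(4S,6E,10E)-1-chloro-12-[(4-methoxybenzyl)oxy]-6,10-dimethyldodeca-6,10-dien-2-yn-4-yl]oxy}dimethylsilane
Conditions: TBSOTf, 2,6-lutidine, CH2Cl2, −78 °C
Reagents that add atoms: tert-butyldimethylsilyl triflate, CC(C)(C)[Si](C)(C)OS(=O)(=O)C(F)(F)F
Why: Silylation with the triflate and a hindered base protects O8 as an ether that cannot act as a leaving group in steps 11 and 13, without displacing the propargylic chloride.

**Step 9**
Reactants: 11 tert-butyl{[(4S,6E,10E)-1-chloro-12-[(4-methoxybenzyl)oxy]-6,10-dimethyldodeca-6,10-dien-2-yn-4-yl]oxy}dimethylsilane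
Product: 12 (2E,6E,9S)-9-[(tert-butyldimethylsilyl)oxy]-12-chloro-3,7-dimethyldodeca-2,6-dien-10-yn-1-ol
Conditions: DDQ, CH2Cl2/pH 7 buffer, 0 °C
Reagents that add atoms: none
Why: Oxidative cleavage of the 4-methoxybenzyl ether with DDQ is orthogonal to the silyl ether, the chloride and the trisubstituted alkenes.

**Step 10**
Reactants: 12 (2E,6E,9S)-9-[(tert-butyldimethylsilyl)oxy]-12-chloro-3,7-dimethyldodeca-2,6-dien-10-yn-1-ol
Product: 13 (2E,6E,9S)-9-[(tert-butyldimethylsilyl)oxy]-12-chloro-3,7-dimethyldodeca-2,6-dien-10-ynal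
Conditions: activated MnO2, CH2Cl2, rt
Reagents that add atoms: none
Why: Manganese dioxide oxidises the primary allylic alcohol to the (E)-enal without isomerising the C4=C5 bond.

**Step 11**
Reactants: 13 (2E,6E,9S)-9-[(tert-butyldimethylsilyl)oxy]-12-chloro-3,7-dimethyldodeca-2,6-dien-10-ynal
Product: 15 (2E,6E,9S)-9-[(tert-butyldimethylsilyl)oxy]-10-ethenylidene-3,7-dimethylcyclodeca-2,6-dien-1-ol (C1 epimers), via propargylchromium dichloride 14 (not isolated)
Conditions: CrCl2 (8 equiv), NaI (cat.), THF/DMF, slow addition of 13 (final 2 mM), rt; aq NH4Cl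
Reagents that add atoms: none
Why: Intramolecular Nozaki–Hiyama (Barbier-type) propargylation: chromium(II) turns the primary propargylic chloride into propargylchromium 14, which adds to the enal carbonyl through its γ-carbon (SE2′) to close the ten-membered ring at C6–C7 and leave the exocyclic 1,1-disubstituted allene, the same ring bond that allylchromium reagents close in germacranolide syntheses; the new C6 carbinol centre forms as a mixture that does not matter.

**Step 12**
Reactants: 15 (2E,6E,9S)-9-[(tert-butyldimethylsilyl)oxy]-10-ethenylidene-3,7-dimethylcyclodeca-2,6-dien-1-ol (C1 epimers)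
Product: 16 (2E,6E,9S)-9-[(tert-butyldimethylsilyl)oxy]-10-ethenylidene-3,7-dimethylcyclodeca-2,6-dien-1-yl acetate (C1 epimers)
Conditions: Ac2O, Et3N, DMAP (cat.), CH2Cl2, 0 °C
Reagents that add atoms: acetic anhydride, CC(=O)OC(C)=O
Why: DMAP-catalysed acetylation installs at C6 the leaving group that is also the acetate delivered to C13 in the next step.

**Step 13**
Reactants: 16 (2E,6E,9S)-9-[(tert-butyldimethylsilyl)oxy]-10-ethenylidene-3,7-dimethylcyclodeca-2,6-dien-1-yl acetate (C1 epimers)
Product: 19 13-acetoxy-8α-[(tert-butyldimethylsilyl)oxy]germacra-1(10)E,4E,7(11)-trien-6α,12-olide, via dienylpalladium acetate 17 (not isolated), via palladium dienoate 18 (not isolated)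
Conditions: Pd2(dba)3·CHCl3 (5 mol %), PCy3 (20 mol %), CsOAc (20 mol %), CO2 (10 atm), DMSO, 60 °C
Reagents that add atoms: carbon dioxide, O=C=O
Why: Proposed new method: Pd(0) should ionise the C6 acetate of 16 (flanked by the allene and the C4=C5 alkene) in the SN2′ sense to the σ-(1,3-dien-2-yl)palladium(II) acetate 17 with Pd on C11, the electron-rich Pd–C11 bond (in equilibrium with its η1-allenylmethyl form, attacked in the SE2′ sense) should insert CO2 to give dienoate 18, and the carboxylate then adds to C6 of the palladium(II)-bound diene while the resulting C7–C11–C13 π-allyl is captured at its CH2 terminus by the acetate released at the start, which returns Pd(0) and makes the sequence redox-neutral. The closest known reaction types are SN2′ oxidative addition of Pd(0) to 2,3-dienyl esters, carboxylation of alkenyl- and η1-allyl-palladium(II) species with CO2, and palladium(II)-mediated 1,4-acyloxylation–lactonisation of conjugated dienes that carry a carboxylic acid; the new element is their coupling in one catalytic cycle, possible because an α-allenyl acetate is an isomer of a diene plus Pd(II)–OAc. One ring is closed, the butenolide, by a 5-endo-trig oxypalladation (O to C6, Pd to C7), feasible because the alkene is activated by the metal. The only new stereocentre, C6, is set in this C–O bond formation: Pd is expected to bind the C6=C7 face opposite the bulky C8 silyloxy group, so that the carboxylate, attacking anti to Pd, ends syn to O8 (6α,8α), the earlier C6 configuration having been erased. The step needs site-selective ionisation (only C6 carries an ester, C8 carries a silyl ether that cannot leave), C–C bond formation at C11 ahead of reversible acetate return or β-hydride elimination (favoured by CO2 pressure, the donor phosphine and DMSO), and acetate capture at C13 instead of C7 (primary versus fully substituted terminus, and only C13 attack gives the conjugated tetrasubstituted butenolide).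

**Step 14**
Reactants: 19 13-acetoxy-8α-[(tert-butyldimethylsilyl)oxy]germacra-1(10)E,4E,7(11)-trien-6α,12-olide
Product: 20 13-acetoxy-8α-hydroxygermacra-1(10)E,4E,7(11)-trien-6α,12-olide
Conditions: HF·pyridine, pyridine, THF, 0 °C → rt
Reagents that add atoms: none
Why: Buffered fluoride desilylation frees O8 under conditions mild enough to spare the acid-sensitive 1(10),4-diene, the allylic acetate and the base-sensitive γ-position of the butenolide.

**Step 15**
Reactants: 20 13-acetoxy-8α-hydroxygermacra-1(10)E,4E,7(11)-trien-6α,12-olide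
Product: 21 8α,13-diacetoxygermacra-1(10)E,4E,7(11)-trien-6α,12-olide
Conditions: Ac2O, pyridine, DMAP (cat.), CH2Cl2, 0 °C
Reagents that add atoms: acetic anhydride, CC(=O)OC(C)=O
Why: Standard acetylation of the secondary alcohol with retention at C8 completes the oxygenation pattern.

**Step 16**
Reactants: 21 8α,13-diacetoxygermacra-1(10)E,4E,7(11)-trien-6α,12-olide
Product: 22 8α,13-diacetoxy-1β,10α:4α,5β-diepoxygermacr-7(11)-en-6α,12-olide (target)
Conditions: mCPBA (2.3 equiv), NaHCO3, CH2Cl2, 0 °C
Reagents that add atoms: meta-chloroperoxybenzoic acid, OOC(=O)c1cccc(Cl)c1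
Why: Prilezhaev epoxidation of both E-trisubstituted ring alkenes on their exposed outer faces in the crossed conformer of the germacra-1(10),4-dienolide (both methyls on the β-face) should give the 1β,10α- and 4α,5β-epoxides (1R,10R and 4R,5R), while the electron-poor butenolide alkene is left alone.

**Compound list**
1 | geraniol, (2E)-3,7-dimethylocta-2,6-dien-1-ol | CC(C)=CCC/C(C)=C/CO | starting material
2 | geranyl 4-methoxybenzyl ether | CC(C)=CCC/C(C)=C/COCc1ccc(OC)cc1 | intermediate
3 | (2E,6E)-8-[(4-methoxybenzyl)oxy]-2,6-dimethylocta-2,6-dien-1-ol | OC/C(C)=C/CC/C(C)=C/COCc1ccc(OC)cc1 | intermediate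
4 | 1-({[(2E,6E)-8-chloro-3,7-dimethylocta-2,6-dien-1-yl]oxy}methyl)-4-methoxybenzene | ClC/C(C)=C/CC/C(C)=C/COCc1ccc(OC)cc1 | intermediate
5 | 4-chlorobut-2-yn-1-ol | OCC#CCCl | starting material
6 | 4-chlorobut-2-ynal | O=CC#CCCl | intermediate
7 | allylbarium chloride from 4 (Ba on the former CH2Cl carbon; not isolated) | Cl[Ba]C/C(C)=C/CC/C(C)=C/COCc1ccc(OC)cc1 | intermediate
8 | rac-(6E,10E)-1-chloro-12-[(4-methoxybenzyl)oxy]-6,10-dimethyldodeca-6,10-dien-2-yn-4-ol | ClCC#CC(O)C/C(C)=C/CC/C(C)=C/COCc1ccc(OC)cc1 | intermediate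
9 | (6E,10E)-1-chloro-12-[(4-methoxybenzyl)oxy]-6,10-dimethyldodeca-6,10-dien-2-yn-4-one | ClCC#CC(=O)C/C(C)=C/CC/C(C)=C/COCc1ccc(OC)cc1 | intermediate
10 | (4S,6E,10E)-1-chloro-12-[(4-methoxybenzyl)oxy]-6,10-dimethyldodeca-6,10-dien-2-yn-4-ol | ClCC#C[C@@H](O)C/C(C)=C/CC/C(C)=C/COCc1ccc(OC)cc1 | intermediate
11 | tert-butyl{[(4S,6E,10E)-1-chloro-12-[(4-methoxybenzyl)oxy]-6,10-dimethyldodeca-6,10-dien-2-yn-4-yl]oxy}dimethylsilane | ClCC#C[C@@H](O[Si](C)(C)C(C)(C)C)C/C(C)=C/CC/C(C)=C/COCc1ccc(OC)cc1 | intermediate
12 | (2E,6E,9S)-9-[(tert-butyldimethylsilyl)oxy]-12-chloro-3,7-dimethyldodeca-2,6-dien-10-yn-1-ol | ClCC#C[C@@H](O[Si](C)(C)C(C)(C)C)C/C(C)=C/CC/C(C)=C/CO | intermediate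
13 | (2E,6E,9S)-9-[(tert-butyldimethylsilyl)oxy]-12-chloro-3,7-dimethyldodeca-2,6-dien-10-ynal | ClCC#C[C@@H](O[Si](C)(C)C(C)(C)C)C/C(C)=C/CC/C(C)=C/C=O | intermediate
14 | propargylchromium(III) dichloride from 13 (not isolated) | Cl[Cr](Cl)CC#C[C@@H](O[Si](C)(C)C(C)(C)C)C/C(C)=C/CC/C(C)=C/C=O | intermediate
15 | (2E,6E,9S)-9-[(tert-butyldimethylsilyl)oxy]-10-ethenylidene-3,7-dimethylcyclodeca-2,6-dien-1-ol, both C1 epimers (C1 = germacrane C6) | OC1/C=C(C)/CC/C=C(C)/C[C@H](O[Si](C)(C)C(C)(C)C)C1=C=C | intermediate
16 | (2E,6E,9S)-9-[(tert-butyldimethylsilyl)oxy]-10-ethenylidene-3,7-dimethylcyclodeca-2,6-dien-1-yl acetate, both C1 epimers | CC(=O)OC1/C=C(C)/CC/C=C(C)/C[C@H](O[Si](C)(C)C(C)(C)C)C1=C=C | intermediate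
17 | σ-(1,3-dien-2-yl)palladium(II) acetate from SN2′ ionisation of 16 (Pd on C11, ring-cis C6=C7, phosphine ligands omitted; not isolated) | C=C([Pd]OC(C)=O)/C1=C/C=C(C)/CC/C=C(C)/C[C@@H]1O[Si](C)(C)C(C)(C)C | intermediate
18 | palladium(II) acetate dienoate after CO2 insertion at C11 (ligands omitted; not isolated) | C=C(C(=O)O[Pd]OC(C)=O)/C1=C/C=C(C)/CC/C=C(C)/C[C@@H]1O[Si](C)(C)C(C)(C)C | intermediate
19 | 13-acetoxy-8α-[(tert-butyldimethylsilyl)oxy]germacra-1(10)E,4E,7(11)-trien-6α,12-olide; [(4S,6E,10E,11aR)-4-[(tert-butyldimethylsilyl)oxy]-6,10-dimethyl-2-oxo-2,4,5,8,9,11a-hexahydrocyclodeca[b]furan-3-yl]methyl acetate | CC(=O)OCC1=C2[C@@H](O[Si](C)(C)C(C)(C)C)C/C(C)=C/CC/C(C)=C/[C@H]2OC1=O | intermediate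
20 | 13-acetoxy-8α-hydroxygermacra-1(10)E,4E,7(11)-trien-6α,12-olide (4S,11aR in the cyclodeca[b]furanone numbering) | CC(=O)OCC1=C2[C@@H](O)C/C(C)=C/CC/C(C)=C/[C@H]2OC1=O | intermediate
21 | 8α,13-diacetoxygermacra-1(10)E,4E,7(11)-trien-6α,12-olide | CC(=O)OCC1=C2[C@@H](OC(C)=O)C/C(C)=C/CC/C(C)=C/[C@H]2OC1=O | intermediate
22 | 8α,13-diacetoxy-1β,10α:4α,5β-diepoxygermacr-7(11)-en-6α,12-olide, (1R,4R,5R,6S,8S,10R) | CC(=O)OCC1=C2[C@@H](OC(C)=O)C[C@@]3(C)O[C@@H]3CC[C@@]3(C)O[C@@H]3[C@H]2OC1=O | target

**Step count**
Total steps: 16. Longest linear sequence: 15 (steps 1–3 and 5–16 from geraniol; step 4 is a one-step side branch).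

**Steps most likely to fail**

1. Step 13 (proposed new method). CO2 insertion into the Pd–C11 bond may be outrun by acetate return or by β-hydride elimination to a tetraene, and the facial selectivity of C–O bond formation at C6 may be poor. The fallback uses known reactions, sets out from 16 and comes back at 19, with the C–C and the C–O bond made in separate operations. Palladium(II)-catalysed SN2′ substitution of the α-allenic acetate by bromide (Pd(OAc)2 cat., LiBr, AcOH, rt) should give the macrocyclic 2-bromo-1,3-diene F1. Bromine–lithium exchange (t-BuLi, THF, −78 °C) and a CO2 quench should give the dienoic acid F2. Palladium(II)-catalysed oxidative 1,4-acetoxy-lactonisation of F2 (Pd(OAc)2 cat., p-benzoquinone, LiOAc, AcOH/acetone, rt) should then close the butenolide with acetate delivered to C13, giving 19.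

2. Step 11. Medium-ring closure may lose to oligomerisation, or the organochromium may react through its α-carbon to give the twelve-membered homopropargylic alcohol. The fallback replaces the in situ Barbier reaction by Lewis acid-promoted SE2′ cyclisation of an isolable propargylstannane, a macrocyclisation type with precedent in terpenoid synthesis; it sets out from 12 and comes back at 15. Displacement of the chloride with Bu3SnLi (2.2 equiv, THF, −78 °C) should give the propargylstannane alcohol F3. MnO2 oxidation should give the stannyl enal F4. BF3·OEt2 (CH2Cl2, −78 °C, high dilution) should then close the ring by attack of the alkyne γ-carbon on the aldehyde, giving 15.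

3. Step 16. The peracid may attack the wrong face of one of the ring alkenes, or the acid by-product may trigger transannular cyclisation of the mono-epoxide. The fallback changes from substrate control to reagent control: Shi epoxidation of 21 with the D-fructose-derived ketone (Oxone, buffered MeCN/dimethoxymethane/water, 0 °C) is expected to deliver (R,R)-epoxides from E-trisubstituted alkenes, which is the sense needed at both C1/C10 and C4/C5, and gives 22 directly without new intermediates.

**Further compounds**
F1 | step 13 | 11-bromo-8α-[(tert-butyldimethylsilyl)oxy]-12-norgermacra-1(10)E,4E,6,11(13)-tetraene (ring-cis C6=C7) | C=C(Br)/C1=C/C=C(C)/CC/C=C(C)/C[C@@H]1O[Si](C)(C)C(C)(C)C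
F2 | step 13 | 8α-[(tert-butyldimethylsilyl)oxy]germacra-1(10)E,4E,6,11(13)-tetraen-12-oic acid (ring-cis C6=C7) | C=C(C(=O)O)/C1=C/C=C(C)/CC/C=C(C)/C[C@@H]1O[Si](C)(C)C(C)(C)C
F3 | step 11 | (2E,6E,9S)-9-[(tert-butyldimethylsilyl)oxy]-3,7-dimethyl-12-(tributylstannyl)dodeca-2,6-dien-10-yn-1-ol | CCCC[Sn](CCCC)(CCCC)CC#C[C@@H](O[Si](C)(C)C(C)(C)C)C/C(C)=C/CC/C(C)=C/CO
F4 | step 11 | (2E,6E,9S)-9-[(tert-butyldimethylsilyl)oxy]-3,7-dimethyl-12-(tributylstannyl)dodeca-2,6-dien-10-ynal | CCCC[Sn](CCCC)(CCCC)CC#C[C@@H](O[Si](C)(C)C(C)(C)C)C/C(C)=C/CC/C(C)=C/C=O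
F0 | step 16 | none | none
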